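**Abbreviations and remarks**

- TBS = tert‑butyldimethylsilyl; TBDPS = tert‑butyldiphenylsilyl; DMP = Dess–Martin periodinane.
- Remark on numbering: germacrane numbering of the target is used for all intermediates. Ring A is the ten‑membered carbocycle C1–C10 (C14 on C10, C15 on C4). Ring B is the γ‑lactone (C6, C7, C11, C12, O; C13 on C11). Ring C is the oxirane (C1, C10, O).
- Assumption: compounds 1, 3, 7, 9, 14 (as paraformaldehyde) and 20 are purchased.
- Remark on the chemistry: compounds 21–23 are expected as mixtures of C1 epimers and are used as such, because step 16 removes this centre.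

## Retrosynthetic overview

1. Late stage: the C11=C13 methylene (E1cB loss of a C13 acetate), the C15 aldehyde (MnO2) and the 1,10‑epoxide (Sharpless epoxidation of the C14 allylic alcohol) are added to a ring A that already carries C6, C7, C8 and both ring‑cis alkenes.
2. Key disconnection C8–C9: SmI2 ketyl–olefin closure of a C8 aldehyde onto C9, ended by loss of a C1 acetate. The enabling feature is that C9–C10(–C14)=C1 is a 2‑carbonyl‑allyl unit: C9 is the free CH2 end of an acrylate whose carbonyl is C14 and whose allylic carbon C1 bears a leaving group, while C8 is a formyl group on C7 of ring B.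
3. The open‑chain precursor: C1–C10 by Morita–Baylis–Hillman reaction of a C1 aldehyde with allyl acrylate (C9, C10, C14); C4=C5 by Wittig reaction of a C5 aldehyde with a formyl ylide (C15, C4–C1).
4. Ring B with C6 is bought as (S)‑5‑(hydroxymethyl)furan‑2(5H)‑one; C7 is set by photochemical conjugate addition of 1,3‑dioxolane (brings C8); C13 comes from enolate hydroxymethylation.
5. Order of rings: ring B (bought) → ring A (step 16) → ring C (step 19).

Key step: step 16

## Route

Step 1
Reactants: 1 (5S)-5-(hydroxymethyl)furan-2(5H)-one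
Product: 2 (5S)-5-(TBS-oxymethyl)furan-2(5H)-one
Conditions: TBSCl, imidazole, DMF, 0 °C to rt
Reagents that add atoms: tert-butyl(chloro)dimethylsilane, CC(C)(C)[Si](C)(C)Cl
Why: Standard silylation of a primary alcohol under mild conditions that leave the acidic γ‑hydrogen at C6 untouched and keep the carbinol out of the radical chemistry of step 2.

Step 2
Reactants: 2 TBS-protected butenolide; 3 1,3-dioxolane
Product: 4 trans-(4S,5S)-4-(1,3-dioxolan-2-yl)-5-(TBS-oxymethyl)oxolan-2-one
Conditions: 3 (solvent), Ph2CO (10 mol%), hν (Hg lamp, Pyrex), degassed, 10 °C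
Reagents that add atoms: none
Why: Benzophenone‑sensitised radical conjugate addition in which the 1,3‑dioxolan‑2‑yl radical adds to the β‑carbon of the butenolide anti to the CH2OTBS group on C6, so C7 is set trans to C6 and C8 arrives as a masked aldehyde.

Step 3
Reactants: 4 dioxolanyl lactone TBS ether
Product: 5 (4S,5S)-4-(1,3-dioxolan-2-yl)-5-(hydroxymethyl)oxolan-2-one
Conditions: TBAF, AcOH, THF, 0 °C to rt
Reagents that add atoms: none
Why: Buffered fluoride desilylation frees the C5 hydroxyl without touching the acetal or opening the lactone.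

Step 4
Reactants: 5 hydroxymethyl lactone
Product: 6 (2S,3S)-3-(1,3-dioxolan-2-yl)-5-oxooxolane-2-carbaldehyde
Conditions: DMP, pyridine, CH2Cl2, 0 °C to rt; used at once
Reagents that add atoms: none
Why: Dess–Martin oxidation gives the C5 aldehyde under near‑neutral conditions, which limits epimerisation at C6.

Step 5
Reactants: 7 (4-bromobutoxy)(tert-butyl)dimethylsilane
Product: 8 [4-(TBS-oxy)butyl]triphenylphosphonium bromide
Conditions: PPh3, MeCN, reflux
Reagents that add atoms: triphenylphosphine, c1ccc(cc1)P(c1ccccc1)c1ccccc1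
Why: SN2 quaternisation of a primary bromide gives the phosphonium salt that carries C1–C4.

Step 6
Reactants: 8 phosphonium bromide; 9 ethyl formate
Product: 11 5-(TBS-oxy)-2-(triphenylphosphanylidene)pentanal, via phosphorus ylide 10 (not isolated)
Conditions: NaN(SiMe3)2, THF, −78 to 0 °C; then 9, −78 °C to rt
Reagents that add atoms: none
Why: C‑formylation of a non‑stabilised ylide with a formate ester gives the formyl‑stabilised ylide, in which C15 is attached to C4.

Step 7
Reactants: 6 lactone aldehyde; 11 formyl ylide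
Product: 12 (2E)-enal with the lactone on C5 and C1 as CH2OTBS
Conditions: toluene, 60 °C
Reagents that add atoms: none
Why: Wittig reaction of a stabilised α‑branched ylide gives the (E)‑2‑alkyl‑2‑enal, so C6 ends trans to the formyl group and cis to C3, which is the ring‑cis C4=C5 geometry of the target.

Step 8
Reactants: 12 enal
Product: 13 C15 allylic alcohol
Conditions: NaBH4, CeCl3·7H2O, MeOH, −40 °C
Reagents that add atoms: none
Why: Luche 1,2‑reduction removes the enal (which would not survive steps 13 and 16) while the lactone is not reduced under these conditions.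

Step 9
Reactants: 13 allylic alcohol lactone; 14 formaldehyde
Product: 16 C13,C15-diol, via dilithium enolate 15 (not isolated)
Conditions: LiN(iPr)2 (2.2 equiv), THF, −78 °C; then 14 (gas from cracked paraformaldehyde), −78 to −20 °C; aq. NH4Cl
Reagents that add atoms: none
Why: Aldol reaction of the lactone enolate with formaldehyde installs C13 on the face of C11 opposite the dioxolanyl group on C7 (trans), giving a masked form of the exocyclic methylene that tolerates all later steps.

Step 10
Reactants: 16 diol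
Product: 17 C13,C15-bis-TBDPS ether
Conditions: TBDPSCl (2.5 equiv), imidazole, DMF, rt
Reagents that add atoms: tert-butyl(chloro)diphenylsilane, CC(C)(C)[Si](Cl)(c1ccccc1)c1ccccc1
Why: Both primary hydroxyls are protected in one operation as acid‑stable silyl ethers that can be told apart from the C1 TBS ether.

Step 11
Reactants: 17 tris-silyl ether
Product: 18 C1 primary alcohol
Conditions: HF·pyridine, pyridine, THF, 0 °C
Reagents that add atoms: none
Why: Buffered HF cleaves the primary TBS ether much faster than the two primary TBDPS ethers and leaves the dioxolane intact.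

Step 12
Reactants: 18 C1 alcohol
Product: 19 C1 aldehyde
Conditions: DMP, pyridine, CH2Cl2, 0 °C to rt
Reagents that add atoms: none
Why: Dess–Martin oxidation of the only free hydroxyl gives the unbranched C1 aldehyde needed for step 13.

Step 13
Reactants: 19 C1 aldehyde; 20 allyl acrylate
Product: 21 Morita–Baylis–Hillman alcohol (C1 carbinol, C9 methylene, C14 allyl ester)
Conditions: 20 (5 equiv), DABCO (1 equiv), neat, rt, several days
Reagents that add atoms: none
Why: Morita–Baylis–Hillman reaction joins C1 to C10 and brings in C9 and C14 from a cheap acrylate; the new C1 centre is formed without control, which is harmless because step 16 destroys it.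

Step 14
Reactants: 21 Morita–Baylis–Hillman alcohol
Product: 22 C1 acetate
Conditions: AcCl, pyridine, CH2Cl2, 0 °C
Reagents that add atoms: acetyl chloride, CC(Cl)=O
Why: O‑Acetylation without a nucleophilic catalyst turns the C1 hydroxyl into the leaving group for step 16 and avoids allylic transposition of the acetate.

Step 15
Reactants: 22 dioxolane acetate
Product: 23 C8 aldehyde (precursor of the ring closure)
Conditions: aq. HCl (1 M), THF, rt; crude product dried azeotropically and used at once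
Reagents that add atoms: water, O
Why: Acid hydrolysis of the dioxolane releases the C8 aldehyde while the allylic acetate, silyl ethers and lactone are stable to dilute acid; the trans arrangement on ring B is the stable one, and the β‑acyloxy aldehyde never meets base.

Step 16
Reactants: 23 C8 aldehyde with C1 acetoxy acrylate
Product: 25 macrocyclic 8-acetate allyl ester (ring A closed; 1(10)E,4E; 6R,7R,8S,11R), via macrocyclic 8-alcohol 24 (not isolated)
Conditions: 23 added over 6 h to SmI2 (2.5 equiv), THF (final 2 mM), 0 °C; then Ac2O, DMAP, 0 °C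
Reagents that add atoms: acetic anhydride, CC(=O)OC(C)=O
Why: Proposed new method: SmI2 should reduce the C8 aldehyde to a samarium ketyl that adds to C9, the free CH2 terminus of the acrylate, the ester‑stabilised C10 radical is reduced by a second SmI2 to a trivalent samarium enolate, and this enolate expels the C1 acetate (E1cB) to give the C1=C10 enoate, the closest known reaction types being the SmI2 ketyl–acrylate reductive coupling (known also for endo closure of eight‑membered rings) and the SmI2‑promoted β‑elimination of β‑acetoxy ester enolates to (E)‑enoates, which have not been joined in a macrocyclisation. Ring A is closed in a 10‑endo‑trig radical addition, helped by the trans‑fused ring B and the ring‑cis C4=C5 bond, which hold C8 and C9 within reach. C8 is set under control of C7: closure trans to ring B forces the forming C8–C9 bond gauche to C7–C6 on the side of H7, so the bulky samarium‑bound oxygen takes the open position anti to C6 and H8 the slot between C6 and C11, which is the (8S) configuration. The C1=C10 geometry is set in the elimination, where a chair‑like samarium chelate and A(1,3) strain place C2 trans to the ester and cis to C9 (ring‑cis), so both C1 epimers converge. The step needs attack at C9 only and ring closure in preference to pinacol coupling or simple reduction; C9 is the sole unhindered β‑carbon of the only electron‑poor alkene in 23 (C15 and C13 are kept at the alcohol level for this reason), and slow addition at high dilution suppresses dimerisation. Acetic anhydride then traps the C8 samarium alkoxide as the acetate of the target, which also blocks migration of the lactone from O6 to O8.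

Step 17
Reactants: 25 macrocyclic allyl ester
Product: 26 C14 carboxylic acid
Conditions: Pd(PPh3)4 (5 mol%), morpholine, THF, rt
Reagents that add atoms: none
Why: Zerovalent palladium ionises the allyl ester and morpholine takes up the allyl group (Tsuji–Trost deallylation), neutral conditions that spare the lactone, the acetate and the silyl ethers.

Step 18
Reactants: 26 C14 acid
Product: 28 C14 allylic alcohol, via mixed carbonic anhydride 27 (not isolated)
Conditions: iBuOCOCl, N-methylmorpholine, THF, −15 °C; then NaBH4, H2O, −15 to 0 °C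
Reagents that add atoms: none
Why: Activation as a mixed anhydride lets NaBH4 reduce C14 alone to the primary alcohol at low temperature, a standard way to reduce an acid in the presence of a lactone and an acetate.

Step 19
Reactants: 28 C14 allylic alcohol
Product: 29 (1R,10R)-1,10-epoxy-14-alcohol
Conditions: Ti(OiPr)4, D-(−)-diethyl tartrate, tBuOOH, 4 Å molecular sieves, CH2Cl2, −20 °C
Reagents that add atoms: tert-butyl hydroperoxide, CC(C)(C)OO
Why: Sharpless asymmetric epoxidation of a 2,3‑disubstituted allylic alcohol (C2 trans to CH2OH) acts only on C1=C10, and the tartrate enantiomer that converts (E)‑hex‑2‑en‑1‑ol into its (2R,3R)‑epoxide delivers oxygen to the corresponding face here, which sets C1 and C10 as (1R,10R) in one event.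

Step 20
Reactants: 29 epoxy alcohol bis-TBDPS ether
Product: 30 C13,C14,C15-triol
Conditions: TBAF, AcOH, THF, rt
Reagents that add atoms: none
Why: Buffered fluoride removes both TBDPS groups without Payne rearrangement of the epoxy alcohol or loss of the C8 acetate.

Step 21
Reactants: 30 triol
Product: 31 15-al C13,C14-diol
Conditions: MnO2, CH2Cl2, rt
Reagents that add atoms: none
Why: MnO2 oxidises only the allylic C15 alcohol to the (E)‑enal, because the C13 hydroxyl and the C14 hydroxyl (now on an oxirane carbon) are not allylic.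

Step 22
Reactants: 31 enal diol
Product: 33 target (1R,4E,6R,7R,8S,10R)-8,14-diacetoxy-1,10-epoxy-15-oxogermacra-4,11(13)-dien-12,6-olide, via 8,13,14-triacetate 32 (not isolated)
Conditions: Ac2O, Et3N, DMAP, CH2Cl2, 0 °C to rt; then DBU, rt
Reagents that add atoms: acetic anhydride, CC(=O)OC(C)=O
Why: Acetylation gives the C14 acetate of the target and turns the C13 hydroxyl into a β‑acetoxy leaving group, which DBU eliminates (E1cB) to form the α‑methylene lactone; the C8 and C14 acetates have no such acidic β‑relationship.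

## Compound list

1 | (5S)-5-(hydroxymethyl)furan-2(5H)-one | O=C1O[C@H](CO)C=C1 | starting material
2 | (5S)-5-{[(tert-butyldimethylsilyl)oxy]methyl}furan-2(5H)-one | O=C1O[C@H](CO[Si](C)(C)C(C)(C)C)C=C1 | intermediate
3 | 1,3-dioxolane | C1COCO1 | starting material
4 | (4S,5S)-5-{[(tert-butyldimethylsilyl)oxy]methyl}-4-(1,3-dioxolan-2-yl)oxolan-2-one (trans) | O=C1O[C@H](CO[Si](C)(C)C(C)(C)C)[C@@H](C2OCCO2)C1 | intermediate
5 | (4S,5S)-4-(1,3-dioxolan-2-yl)-5-(hydroxymethyl)oxolan-2-one | O=C1O[C@H](CO)[C@@H](C2OCCO2)C1 | intermediate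
6 | (2S,3S)-3-(1,3-dioxolan-2-yl)-5-oxooxolane-2-carbaldehyde | O=C1O[C@H](C=O)[C@@H](C2OCCO2)C1 | intermediate
7 | (4-bromobutoxy)(tert-butyl)dimethylsilane | BrCCCCO[Si](C)(C)C(C)(C)C | starting material
8 | {4-[(tert-butyldimethylsilyl)oxy]butyl}triphenylphosphonium bromide | CC(C)(C)[Si](C)(C)OCCCC[P+](c1ccccc1)(c1ccccc1)c1ccccc1.[Br-] | intermediate
9 | ethyl formate | CCOC=O | starting material
10 | {4-[(tert-butyldimethylsilyl)oxy]butylidene}triphenyl-λ5-phosphane | CC(C)(C)[Si](C)(C)OCCCC=P(c1ccccc1)(c1ccccc1)c1ccccc1 | intermediate (not isolated)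
11 | 5-[(tert-butyldimethylsilyl)oxy]-2-(triphenyl-λ5-phosphanylidene)pentanal | O=CC(CCCO[Si](C)(C)C(C)(C)C)=P(c1ccccc1)(c1ccccc1)c1ccccc1 | intermediate
12 | (2E)-5-[(TBS)oxy]-2-{[(2R,3S)-3-(1,3-dioxolan-2-yl)-5-oxooxolan-2-yl]methylidene}pentanal | O=C1O[C@H](/C=C(/C=O)CCCO[Si](C)(C)C(C)(C)C)[C@@H](C2OCCO2)C1 | intermediate
13 | (4S,5R)-5-[(1E)-5-[(TBS)oxy]-2-(hydroxymethyl)pent-1-en-1-yl]-4-(1,3-dioxolan-2-yl)oxolan-2-one | O=C1O[C@H](/C=C(/CO)CCCO[Si](C)(C)C(C)(C)C)[C@@H](C2OCCO2)C1 | intermediate
14 | formaldehyde (gas from paraformaldehyde) | C=O | starting material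
15 | dilithium salt of 13 (lactone enolate at C11/C12 and C15 alkoxide) | [Li+].[Li+].[O-]C1=C[C@H](C2OCCO2)[C@@H](/C=C(/C[O-])CCCO[Si](C)(C)C(C)(C)C)O1 | intermediate (not isolated)
16 | (3R,4S,5R)-5-[(1E)-5-[(TBS)oxy]-2-(hydroxymethyl)pent-1-en-1-yl]-4-(1,3-dioxolan-2-yl)-3-(hydroxymethyl)oxolan-2-one | O=C1O[C@H](/C=C(/CO)CCCO[Si](C)(C)C(C)(C)C)[C@@H](C2OCCO2)[C@@H]1CO | intermediate
17 | (3R,4S,5R)-5-[(1E)-5-[(TBS)oxy]-2-{[(TBDPS)oxy]methyl}pent-1-en-1-yl]-3-{[(TBDPS)oxy]methyl}-4-(1,3-dioxolan-2-yl)oxolan-2-one | O=C1O[C@H](/C=C(/CO[Si](c2ccccc2)(c3ccccc3)C(C)(C)C)CCCO[Si](C)(C)C(C)(C)C)[C@@H](C4OCCO4)[C@@H]1CO[Si](c5ccccc5)(c6ccccc6)C(C)(C)C | intermediate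
18 | (3R,4S,5R)-5-[(1E)-5-hydroxy-2-{[(TBDPS)oxy]methyl}pent-1-en-1-yl]-3-{[(TBDPS)oxy]methyl}-4-(1,3-dioxolan-2-yl)oxolan-2-one | O=C1O[C@H](/C=C(/CO[Si](c2ccccc2)(c3ccccc3)C(C)(C)C)CCCO)[C@@H](C4OCCO4)[C@@H]1CO[Si](c5ccccc5)(c6ccccc6)C(C)(C)C | intermediate
19 | (4E)-4-{[(TBDPS)oxy]methyl}-5-[(2R,3S,4R)-4-{[(TBDPS)oxy]methyl}-3-(1,3-dioxolan-2-yl)-5-oxooxolan-2-yl]pent-4-enal | O=C1O[C@H](/C=C(/CO[Si](c2ccccc2)(c3ccccc3)C(C)(C)C)CCC=O)[C@@H](C4OCCO4)[C@@H]1CO[Si](c5ccccc5)(c6ccccc6)C(C)(C)C | intermediate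
20 | allyl acrylate (prop-2-en-1-yl prop-2-enoate) | C=CC(=O)OCC=C | starting material
21 | allyl (6E)-3-hydroxy-2-methylidene-6-{[(TBDPS)oxy]methyl}-7-[(2R,3S,4R)-4-{[(TBDPS)oxy]methyl}-3-(1,3-dioxolan-2-yl)-5-oxooxolan-2-yl]hept-6-enoate (both epimers at the carbinol, C1 of the target) | O=C1O[C@H](/C=C(/CO[Si](c2ccccc2)(c3ccccc3)C(C)(C)C)CCC(O)C(=C)C(=O)OCC=C)[C@@H](C4OCCO4)[C@@H]1CO[Si](c5ccccc5)(c6ccccc6)C(C)(C)C | intermediate
22 | 3-acetate of 21 (allyl (6E)-3-acetoxy-2-methylidene-…hept-6-enoate, both C1 epimers) | O=C1O[C@H](/C=C(/CO[Si](c2ccccc2)(c3ccccc3)C(C)(C)C)CCC(OC(C)=O)C(=C)C(=O)OCC=C)[C@@H](C4OCCO4)[C@@H]1CO[Si](c5ccccc5)(c6ccccc6)C(C)(C)C | intermediate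
23 | allyl (6E)-3-acetoxy-2-methylidene-6-{[(TBDPS)oxy]methyl}-7-[(2R,3S,4R)-3-formyl-4-{[(TBDPS)oxy]methyl}-5-oxooxolan-2-yl]hept-6-enoate (both C1 epimers) | O=C1O[C@H](/C=C(/CO[Si](c2ccccc2)(c3ccccc3)C(C)(C)C)CCC(OC(C)=O)C(=C)C(=O)OCC=C)[C@@H](C=O)[C@@H]1CO[Si](c4ccccc4)(c5ccccc5)C(C)(C)C | intermediate
24 | allyl (1(10)E,4E,6R,7R,8S,11R)-8-hydroxy-13,15-bis[(TBDPS)oxy]germacra-1(10),4-dien-12,6-olid-14-oate (present as its trivalent samarium alkoxide) | O=C1O[C@@H]2/C=C(/CO[Si](c3ccccc3)(c4ccccc4)C(C)(C)C)CC/C=C(/C(=O)OCC=C)C[C@H](O)[C@H]2[C@@H]1CO[Si](c5ccccc5)(c6ccccc6)C(C)(C)C | intermediate (not isolated)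
25 | allyl (1(10)E,4E,6R,7R,8S,11R)-8-acetoxy-13,15-bis[(TBDPS)oxy]germacra-1(10),4-dien-12,6-olid-14-oate | O=C1O[C@@H]2/C=C(/CO[Si](c3ccccc3)(c4ccccc4)C(C)(C)C)CC/C=C(/C(=O)OCC=C)C[C@H](OC(C)=O)[C@H]2[C@@H]1CO[Si](c5ccccc5)(c6ccccc6)C(C)(C)C | intermediate
26 | (1(10)E,4E,6R,7R,8S,11R)-8-acetoxy-13,15-bis[(TBDPS)oxy]germacra-1(10),4-dien-12,6-olid-14-oic acid | O=C1O[C@@H]2/C=C(/CO[Si](c3ccccc3)(c4ccccc4)C(C)(C)C)CC/C=C(/C(=O)O)C[C@H](OC(C)=O)[C@H]2[C@@H]1CO[Si](c5ccccc5)(c6ccccc6)C(C)(C)C | intermediate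
27 | mixed anhydride of 26 with isobutyl hydrogen carbonate | O=C1O[C@@H]2/C=C(/CO[Si](c3ccccc3)(c4ccccc4)C(C)(C)C)CC/C=C(/C(=O)OC(=O)OCC(C)C)C[C@H](OC(C)=O)[C@H]2[C@@H]1CO[Si](c5ccccc5)(c6ccccc6)C(C)(C)C | intermediate (not isolated)
28 | (1(10)E,4E,6R,7R,8S,11R)-8-acetoxy-14-hydroxy-13,15-bis[(TBDPS)oxy]germacra-1(10),4-dien-12,6-olide | O=C1O[C@@H]2/C=C(/CO[Si](c3ccccc3)(c4ccccc4)C(C)(C)C)CC/C=C(/CO)C[C@H](OC(C)=O)[C@H]2[C@@H]1CO[Si](c5ccccc5)(c6ccccc6)C(C)(C)C | intermediate
29 | (1R,4E,6R,7R,8S,10R,11R)-8-acetoxy-1,10-epoxy-14-hydroxy-13,15-bis[(TBDPS)oxy]germacr-4-en-12,6-olide | O=C1O[C@@H]2/C=C(/CO[Si](c3ccccc3)(c4ccccc4)C(C)(C)C)CC[C@H]5O[C@@]5(CO)C[C@H](OC(C)=O)[C@H]2[C@@H]1CO[Si](c6ccccc6)(c7ccccc7)C(C)(C)C | intermediate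
30 | (1R,4E,6R,7R,8S,10R,11R)-8-acetoxy-1,10-epoxy-13,14,15-trihydroxygermacr-4-en-12,6-olide | O=C1O[C@@H]2/C=C(/CO)CC[C@H]3O[C@@]3(CO)C[C@H](OC(C)=O)[C@H]2[C@@H]1CO | intermediate
31 | (1R,4E,6R,7R,8S,10R,11R)-8-acetoxy-1,10-epoxy-13,14-dihydroxy-15-oxogermacr-4-en-12,6-olide | O=C1O[C@@H]2/C=C(/C=O)CC[C@H]3O[C@@]3(CO)C[C@H](OC(C)=O)[C@H]2[C@@H]1CO | intermediate
32 | (1R,4E,6R,7R,8S,10R,11R)-8,13,14-triacetoxy-1,10-epoxy-15-oxogermacr-4-en-12,6-olide | O=C1O[C@@H]2/C=C(/C=O)CC[C@H]3O[C@@]3(COC(C)=O)C[C@H](OC(C)=O)[C@H]2[C@@H]1COC(C)=O | intermediate (not isolated)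
33 | (1R,4E,6R,7R,8S,10R)-8,14-diacetoxy-1,10-epoxy-15-oxogermacra-4,11(13)-dien-12,6-olide (CNP0211286.1) | C=C1C(=O)O[C@@H]2/C=C(/C=O)CC[C@H]3O[C@@]3(COC(C)=O)C[C@H](OC(C)=O)[C@@H]12 | target

## Step count and risks

Total step count: 22. Longest linear sequence: 20 steps (steps 1–4 and 7–22; steps 5 and 6 are the side branch).

**1. Step 16 (Proposed new method).**
What may go wrong:
- the acetoxy acrylate is reduced in competition with the aldehyde, giving an allyl samarium species that attacks C8 through C1 or is simply protonated;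
- two molecules undergo pinacol coupling;
- facial selectivity at C8 is poor.

Fallback (known chemistry; sets out from 19, returns at 28). Nozaki–Hiyama–Kishi addition of (2‑bromoallyl)trimethylsilane to aldehyde 19 (CrCl2, cat. NiCl2, DMF) would give the C1 carbinol that carries a 2‑[(trimethylsilyl)methyl]vinyl group, allylsilane carbinol F1. Silylation (TBSOTf, 2,6‑lutidine) would give the C1 TBS ether F2, and dilute‑acid hydrolysis of the dioxolane the C8 aldehyde F3. An intramolecular Hosomi–Sakurai allylation (BF3·OEt2, CH2Cl2, −78 °C, high dilution) would then close ring A at the same C8–C9 bond through the CH2 terminus of the allylsilane. Both CH2 arms on C10 are equivalent, so no regiochemical question arises, and C8 is set by Felkin–Anh control from C7; the product is the macrocyclic exo‑methylene alcohol F4 (C10=C14). Acetylation (Ac2O, pyridine) would give the 8‑acetate F5, and HF·pyridine would remove the secondary TBS group to give the C1 allylic alcohol F6. A rhenium‑oxo‑catalysed 1,3‑transposition of the allylic alcohol (Ph3SiOReO3, Et2O, 0 °C) would finally move the hydroxyl to C14 and the alkene into the ring with C2 trans to C14, which is compound 28.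

**2. Step 13.**
What may go wrong: the amine‑catalysed addition is slow, and during that time the enolisable C1 aldehyde self‑condenses.

Fallback (sets out from 19, returns at 21). Hydroalumination of allyl propiolate (iBu2AlH, N‑methylmorpholine N‑oxide, THF, 0 °C) would give the α‑aluminated acrylate, vinylalane F7, which adds to aldehyde 19 at 0 °C to give 21 directly. This stoichiometric vinylalumination does not depend on the reversible amine addition.

**3. Step 19.**
What may go wrong: oxygen transfer from the titanium–tartrate complex to the hindered, ring‑bound allylic alcohol is slow, or the ring conformation opposes the face demanded by the tartrate.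

Fallback (sets out from 28, returns at 29). Hydroxyl‑directed epoxidation with VO(acac)2 and tBuOOH (CH2Cl2, 0 °C) would form a vanadate ester of the C14 hydroxyl that delivers oxygen to C1=C10 alone. The face is then chosen by the ring substituents (the C8 acetate and ring B) and not by a chiral ligand. This gives 29 if the ring favours the (1R,10R) face, which would have to be established on the first sample.

## Further compounds

F1 | step 16 | C1 carbinol from 19 with a 2-[(trimethylsilyl)methyl]vinyl group on C10 (both C1 epimers) | O=C1O[C@H](/C=C(/CO[Si](c2ccccc2)(c3ccccc3)C(C)(C)C)CCC(O)C(=C)C[Si](C)(C)C)[C@@H](C4OCCO4)[C@@H]1CO[Si](c5ccccc5)(c6ccccc6)C(C)(C)C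
F2 | step 16 | C1 TBS ether of F1 | O=C1O[C@H](/C=C(/CO[Si](c2ccccc2)(c3ccccc3)C(C)(C)C)CCC(O[Si](C)(C)C(C)(C)C)C(=C)C[Si](C)(C)C)[C@@H](C4OCCO4)[C@@H]1CO[Si](c5ccccc5)(c6ccccc6)C(C)(C)C
F3 | step 16 | C8 aldehyde from F2 | O=C1O[C@H](/C=C(/CO[Si](c2ccccc2)(c3ccccc3)C(C)(C)C)CCC(O[Si](C)(C)C(C)(C)C)C(=C)C[Si](C)(C)C)[C@@H](C=O)[C@@H]1CO[Si](c4ccccc4)(c5ccccc5)C(C)(C)C
F4 | step 16 | macrocyclic (8S)-alcohol with C10=C14 exocyclic methylene and C1 OTBS | O=C1O[C@@H]2/C=C(/CO[Si](c3ccccc3)(c4ccccc4)C(C)(C)C)CCC(O[Si](C)(C)C(C)(C)C)C(=C)C[C@H](O)[C@H]2[C@@H]1CO[Si](c5ccccc5)(c6ccccc6)C(C)(C)C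
F5 | step 16 | 8-acetate of F4 | O=C1O[C@@H]2/C=C(/CO[Si](c3ccccc3)(c4ccccc4)C(C)(C)C)CCC(O[Si](C)(C)C(C)(C)C)C(=C)C[C@H](OC(C)=O)[C@H]2[C@@H]1CO[Si](c5ccccc5)(c6ccccc6)C(C)(C)C
F6 | step 16 | C1 allylic alcohol from F5 (8-acetate, C10=C14 methylene) | O=C1O[C@@H]2/C=C(/CO[Si](c3ccccc3)(c4ccccc4)C(C)(C)C)CCC(O)C(=C)C[C@H](OC(C)=O)[C@H]2[C@@H]1CO[Si](c5ccccc5)(c6ccccc6)C(C)(C)C
F7 | step 13 | allyl 2-(diisobutylalumanyl)prop-2-enoate | C=C(C(=O)OCC=C)[Al](CC(C)C)CC(C)C
F0 | step 19 | none | none
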